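The target reads as epicatechin-(4β→6)-ent-epicatechin joined 4α→8 to a second copy of itself, so one protected dimer serves twice. In that dimer the upper pyran (ring C) is disconnected at O1–C8a. Ring A carries its C5 and C7 oxygens meta to C8a, so a fluorine there leaves by addition–elimination despite the donor groups. The precursor is an α-benzyloxy aldehyde (C2) on a diarylmethine (C4) that already sits on C6 of 8-bromo-ent-epicatechin. One operation adds the ring B Grignard reagent under chelation control, sets C2, and lets the alkoxide close O1–C8a with the C2–O bond untouched, which delivers the 2,3-cis series.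

Key step: step 11

Remark on the chemistry: read from the top of the chain, the four units are (2R,3R)-epicatechin, (2S,3S)-ent-epicatechin, (2R,3R)-epicatechin and (2S,3S)-ent-epicatechin, every interflavan bond is 3,4-trans, and (+)-epicatechin (the 2S,3S enantiomer) is taken as a purchasable compound.
Remark on numbering: flavan numbering of the upper unit (C2, C3, C4, C4a to C8a, rings A, B, C) is also used for its open-chain precursors.

Step 1
Reactants: 1 5-fluororesorcinol
Product: 2 1,3-bis(benzyloxy)-5-fluorobenzene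
Conditions: BnBr, K2CO3, DMF, 60 °C
Reagents that add atoms: benzyl bromide BrCc1ccccc1
Why: Williamson ether synthesis on both phenols, with the C–F bond inert to carbonate.

Step 2
Reactants: 2 1,3-bis(benzyloxy)-5-fluorobenzene
Product: 4 2,4-bis(benzyloxy)-6-fluorobenzaldehyde, via aryl iminium chloride 3 (not isolated)
Conditions: POCl3, DMF, 0 → 60 °C; then ice-water
Reagents that add atoms: N,N-dimethylformamide CN(C)C=O; water O
Why: Vilsmeier–Haack formylation should go para to one benzyloxy group and ortho to the small fluorine, because the position between the two benzyloxy groups is the most crowded one.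

Step 3
Reactants: 5 (R)-4-benzyloxazolidin-2-one; 6 benzyloxyacetyl chloride
Product: 7 (R)-4-benzyl-3-[(benzyloxy)acetyl]oxazolidin-2-one
Conditions: n-BuLi, THF, −78 °C; then 6, −78 → 0 °C
Reagents that add atoms: none
Why: N-acylation of the lithiated oxazolidinone with the acid chloride is the standard entry to an Evans glycolate imide.

Step 4
Reactants: 7 (R)-4-benzyl-3-[(benzyloxy)acetyl]oxazolidin-2-one; 4 2,4-bis(benzyloxy)-6-fluorobenzaldehyde
Product: 10 syn-aldol imide (2R,3S), via Z boron enolate 8 (not isolated), via boron aldolate 9 (not isolated)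
Conditions: Bu2BOTf, Et3N, CH2Cl2, −78 → 0 °C; 4, −78 → 0 °C; then H2O2, MeOH, pH 7 buffer
Reagents that add atoms: none
Why: Evans syn-glycolate aldol reaction through the Z boron enolate and a Zimmerman–Traxler chair, in which the (R)-benzyl group of the auxiliary sets the benzyloxy-bearing carbon (later C3), while the carbinol center (later C4) is formed syn but is erased by ionisation in step 9.

Step 5
Reactants: 10 syn-aldol imide (2R,3S)
Product: 11 (1S,2S)-2-(benzyloxy)-1-[2,4-bis(benzyloxy)-6-fluorophenyl]propane-1,3-diol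
Conditions: LiBH4, MeOH (1 equiv), THF, 0 °C
Reagents that add atoms: none
Why: Hydride reduction of the exocyclic imide carbonyl (reductive auxiliary removal) releases the primary alcohol that will become C2 and does not touch the benzyloxy-bearing stereocenter.

Step 6
Reactants: 12 (+)-epicatechin
Product: 13 5,7,3',4'-tetra-O-benzyl-ent-epicatechin
Conditions: BnBr, K2CO3, DMF, 0 °C → rt
Reagents that add atoms: benzyl bromide BrCc1ccccc1
Why: Williamson ether synthesis on the four phenols with a mild carbonate base, which leaves the C3 hydroxyl free and avoids ring opening and C2 epimerisation.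

Step 7
Reactants: 13 5,7,3',4'-tetra-O-benzyl-ent-epicatechin
Product: 14 3,5,7,3',4'-penta-O-benzyl-ent-epicatechin
Conditions: NaH, BnBr, DMF, 0 °C → rt
Reagents that add atoms: benzyl bromide BrCc1ccccc1
Why: Williamson ether synthesis on the secondary alkoxide, so that no hydroxyl of this unit can be oxidised in step 10 or deprotonated in step 11.

Step 8
Reactants: 14 3,5,7,3',4'-penta-O-benzyl-ent-epicatechin
Product: 15 8-bromo-3,5,7,3',4'-penta-O-benzyl-ent-epicatechin
Conditions: NBS, CH2Cl2, −78 → 0 °C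
Reagents that add atoms: N-bromosuccinimide O=C1CCC(=O)N1Br
Why: Electrophilic aromatic bromination takes C8, the most nucleophilic position of a 5,7-di-O-benzyl flavan, and the halogen cap leaves C6 as the only open position of that ring.

Step 9
Reactants: 11 (1S,2S)-2-(benzyloxy)-1-[2,4-bis(benzyloxy)-6-fluorophenyl]propane-1,3-diol; 15 8-bromo-3,5,7,3',4'-penta-O-benzyl-ent-epicatechin
Product: 16 open-chain adduct (2R,3S)-propan-1-ol
Conditions: 15 (2 equiv), BF3·OEt2 (0.5 equiv), 4 Å MS, CH2Cl2, −78 → −30 °C, slow addition of 11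
Reagents that add atoms: none
Why: Friedel–Crafts alkylation through the ring A benzylic cation at C4, which only C6 of 15 can intercept because C8 is capped, and with C3–H held in the cation plane by allylic 1,3-strain the arene should enter on the face away from the CH2OH arm and next to the slim benzyloxy group, giving the C3/C4 relationship that becomes 3,4-trans.

Step 10
Reactants: 16 open-chain adduct (2R,3S)-propan-1-ol
Product: 17 open-chain aldehyde (2R,3S)-propanal
Conditions: Dess–Martin periodinane, CH2Cl2, 0 °C → rt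
Reagents that add atoms: none
Why: Dess–Martin oxidation of the only free hydroxyl under non-epimerising conditions, to which aryl bromide, aryl fluoride and benzyl ethers are inert.

Step 11
Reactants: 17 open-chain aldehyde (2R,3S)-propanal; 18 1,2-bis(benzyloxy)-4-bromobenzene
Product: 22 protected dimer penta-O-benzyl-epicatechin-(4β→6)-8-bromo-penta-O-benzyl-ent-epicatechin, via aryl Grignard reagent 19 (not isolated), via bromomagnesium alkoxide 20 (not isolated), via potassium alkoxide 21 (not isolated)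
Conditions: 18, Mg, THF, rt; add to 17, MgBr2·OEt2, toluene, −78 °C; then KOt-Bu, DMPU, −78 → 60 °C
Reagents that add atoms: none
Why: MgBr2 ties the aldehyde oxygen and the C3 benzyloxy oxygen into a five-membered Cram chelate, 19 adds to C2 from the face opposite the bulky C4 diarylmethine, and after magnesium-to-potassium exchange alkoxide 21 attacks C8a of ring A, forms a Meisenheimer adduct and expels fluoride (SNAr, addition–elimination). Both halves are known reaction types, namely chelation-controlled Grignard addition to α-alkoxy aldehydes and pyran closure of flavan-3-ols by alkoxide displacement of fluoride from a 3,5-dialkoxyfluoroarene, and they are only run in one flask here. Ring C closes as a six-membered ring, formally 6-exo-trig on the C8a=C8 bond. C2 is the only new stereocenter and is set by the chelate syn to C3–O, and because the C2–O bond is never broken this syn relationship maps onto the 2,3-cis flavan, which closures through a C2 cation do not favour. The step needs one oxygen nucleophile and one site: C3–O is benzylated so no dihydrobenzofuran can form, ring A holds the only C–F bond, its C5 and C7 oxygens are meta to C8a and so stabilise the anionic adduct inductively without feeding charge into it, and C8–Br of the lower unit has neither that pattern nor an ortho hydrogen.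

Step 12
Reactants: 22 protected dimer (one part of the material)
Product: 23 protected dimer with a 4α-(2-ethoxyethoxy) group on the lower unit
Conditions: DDQ, 2-ethoxyethanol, CH2Cl2, rt
Reagents that add atoms: 2-ethoxyethanol CCOCCO
Why: DDQ benzylic oxidation by hydride abstraction at the only CH2 of the skeleton, C4 of the lower unit, whose quasi-axial C–H overlaps with its ring A whereas C4–H of the upper unit lies near the plane of both flanking arenes, and the alcohol should add anti to C3–OBn (3,4-trans).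

Step 13
Reactants: 23 protected dimer with a 4α-(2-ethoxyethoxy) group on the lower unit; 22 protected dimer
Product: 24 eicosa-O-benzyl dibromo tetramer
Conditions: 22 (3 equiv), Me3SiOTf (cat.), CH2Cl2, −78 °C
Reagents that add atoms: none
Why: Lewis acid ionisation of the C4 ether and Friedel–Crafts capture by C8 of the upper unit of 22, its most nucleophilic open position since C8 of its lower unit is brominated, from the face anti to C3–OBn and the C2 aryl group of the ent-epicatechin cation, which gives the 4α→8, 3,4-trans bond while the excess of 22 holds back self-condensation of 23.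

Step 14
Reactants: 24 eicosa-O-benzyl dibromo tetramer
Product: 25 target
Conditions: H2 (1 atm), Pd(OH)2/C, Et3N, THF/MeOH/H2O, rt
Reagents that add atoms: none
Why: Catalytic hydrogenolysis removes all twenty benzyl ethers and both aryl bromine caps in one operation, with Et3N taking up HBr so that the acid-labile interflavan bonds and all stereocenters are kept.

Compound list
1 | 5-fluororesorcinol (5-fluorobenzene-1,3-diol) | Oc1cc(O)cc(F)c1 | starting material
2 | 1,3-bis(benzyloxy)-5-fluorobenzene | Fc1cc(OCc2ccccc2)cc(OCc2ccccc2)c1 | intermediate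
3 | [2,4-bis(benzyloxy)-6-fluorobenzylidene]dimethyliminium chloride | C[N+](C)=Cc1c(F)cc(OCc2ccccc2)cc1OCc1ccccc1.[Cl-] | intermediate
4 | 2,4-bis(benzyloxy)-6-fluorobenzaldehyde (ring A block) | O=Cc1c(F)cc(OCc2ccccc2)cc1OCc1ccccc1 | intermediate
5 | (R)-4-benzyloxazolidin-2-one | O=C1N[C@H](Cc2ccccc2)CO1 | starting material
6 | benzyloxyacetyl chloride | O=C(Cl)COCc1ccccc1 | starting material
7 | (R)-4-benzyl-3-[(benzyloxy)acetyl]oxazolidin-2-one | O=C(COCc1ccccc1)N1[C@H](Cc2ccccc2)COC1=O | intermediate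
8 | Z dibutylboron enolate of 7 | CCCCB(CCCC)O/C(=C\OCc1ccccc1)N1[C@H](Cc2ccccc2)COC1=O | intermediate
9 | dibutylboron aldolate of 10 | c1ccccc1COc1cc(OCc2ccccc2)c([C@H](OB(CCCC)CCCC)[C@H](C(=O)N2[C@H](Cc3ccccc3)COC2=O)OCc2ccccc2)c(F)c1 | intermediate
10 | (R)-4-benzyl-3-{(2R,3S)-2-(benzyloxy)-3-[2,4-bis(benzyloxy)-6-fluorophenyl]-3-hydroxypropanoyl}oxazolidin-2-one (syn aldol) | c1ccccc1COc1cc(OCc2ccccc2)c([C@H](O)[C@H](C(=O)N2[C@H](Cc3ccccc3)COC2=O)OCc2ccccc2)c(F)c1 | intermediate
11 | (1S,2S)-2-(benzyloxy)-1-[2,4-bis(benzyloxy)-6-fluorophenyl]propane-1,3-diol | c1ccccc1COc1cc(OCc2ccccc2)c([C@H](O)[C@H](CO)OCc2ccccc2)c(F)c1 | intermediate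
12 | (+)-epicatechin (ent-epicatechin, 2S,3S) | Oc1cc(O)c2C[C@H](O)[C@H](c3ccc(O)c(O)c3)Oc2c1 | starting material
13 | 5,7,3',4'-tetra-O-benzyl-ent-epicatechin (2S,3S) | c1ccccc1COc1cc(OCc2ccccc2)c2C[C@H](O)[C@H](c3ccc(OCc4ccccc4)c(OCc4ccccc4)c3)Oc2c1 | intermediate
14 | 3,5,7,3',4'-penta-O-benzyl-ent-epicatechin (2S,3S) | c1ccccc1COc1cc(OCc2ccccc2)c2C[C@H](OCc3ccccc3)[C@H](c3ccc(OCc4ccccc4)c(OCc4ccccc4)c3)Oc2c1 | intermediate
15 | 8-bromo-3,5,7,3',4'-penta-O-benzyl-ent-epicatechin (2S,3S) | c1ccccc1COc1cc(OCc2ccccc2)c2C[C@H](OCc3ccccc3)[C@H](c3ccc(OCc4ccccc4)c(OCc4ccccc4)c3)Oc2c1Br | intermediate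
16 | (2R,3S)-2-(benzyloxy)-3-[2,4-bis(benzyloxy)-6-fluorophenyl]-3-[(2S,3S)-8-bromo-penta-O-benzyl-ent-epicatechin-6-yl]propan-1-ol | c9ccccc9COc1cc(OCc9ccccc9)c([C@@H]([C@H](CO)OCc9ccccc9)c2c(OCc9ccccc9)c(Br)c3c(c2OCc9ccccc9)C[C@H](OCc9ccccc9)[C@H](c8ccc(OCc9ccccc9)c(OCc9ccccc9)c8)O3)c(F)c1 | intermediate
17 | (2R,3S)-2-(benzyloxy)-3-[2,4-bis(benzyloxy)-6-fluorophenyl]-3-[(2S,3S)-8-bromo-penta-O-benzyl-ent-epicatechin-6-yl]propanal | c9ccccc9COc1cc(OCc9ccccc9)c([C@@H]([C@H](C=O)OCc9ccccc9)c2c(OCc9ccccc9)c(Br)c3c(c2OCc9ccccc9)C[C@H](OCc9ccccc9)[C@H](c8ccc(OCc9ccccc9)c(OCc9ccccc9)c8)O3)c(F)c1 | intermediate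
18 | 1,2-bis(benzyloxy)-4-bromobenzene (ring B block) | Brc1ccc(OCc2ccccc2)c(OCc2ccccc2)c1 | starting material
19 | 3,4-bis(benzyloxy)phenylmagnesium bromide | Br[Mg]c1ccc(OCc2ccccc2)c(OCc2ccccc2)c1 | intermediate
20 | bromomagnesium (1R,2R,3S)-alkoxide from addition of 19 to 17 (C2–O and C3–O syn) | c9ccccc9COc1cc(OCc9ccccc9)c([C@@H]([C@H]([C@H](O[Mg]Br)c8ccc(OCc9ccccc9)c(OCc9ccccc9)c8)OCc9ccccc9)c2c(OCc9ccccc9)c(Br)c3c(c2OCc9ccccc9)C[C@H](OCc9ccccc9)[C@H](c8ccc(OCc9ccccc9)c(OCc9ccccc9)c8)O3)c(F)c1 | intermediate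
21 | potassium (1R,2R,3S)-alkoxide, same skeleton as 20 | c9ccccc9COc1cc(OCc9ccccc9)c([C@@H]([C@H]([C@H]([O-])c8ccc(OCc9ccccc9)c(OCc9ccccc9)c8)OCc9ccccc9)c2c(OCc9ccccc9)c(Br)c3c(c2OCc9ccccc9)C[C@H](OCc9ccccc9)[C@H](c8ccc(OCc9ccccc9)c(OCc9ccccc9)c8)O3)c(F)c1.[K+] | intermediate
22 | 3,5,7,3',4'-penta-O-benzyl-epicatechin-(4β→6)-8-bromo-3,5,7,3',4'-penta-O-benzyl-ent-epicatechin (upper unit 2R,3R, 2,3-cis-3,4-trans; lower unit 2S,3S) | c9ccccc9COc1cc(OCc9ccccc9)c2c(c1)O[C@H](c8ccc(OCc9ccccc9)c(OCc9ccccc9)c8)[C@H](OCc9ccccc9)[C@H]2c1c(OCc9ccccc9)c(Br)c2c(c1OCc9ccccc9)C[C@H](OCc9ccccc9)[C@H](c8ccc(OCc9ccccc9)c(OCc9ccccc9)c8)O2 | intermediate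
23 | 22 with a 4α-(2-ethoxyethoxy) group (3,4-trans) at C4 of the lower unit | c9ccccc9COc1cc(OCc9ccccc9)c2c(c1)O[C@H](c8ccc(OCc9ccccc9)c(OCc9ccccc9)c8)[C@H](OCc9ccccc9)[C@H]2c1c(OCc9ccccc9)c(Br)c2c(c1OCc9ccccc9)[C@@H](OCCOCC)[C@H](OCc9ccccc9)[C@H](c8ccc(OCc9ccccc9)c(OCc9ccccc9)c8)O2 | intermediate
24 | eicosa-O-benzyl tetramer with bromine at C8 of units 2 and 4, connectivity (4β→6), (4α→8), (4β→6), all 3,4-trans | c9ccccc9COc1cc(OCc9ccccc9)c2c(c1)O[C@H](c8ccc(OCc9ccccc9)c(OCc9ccccc9)c8)[C@H](OCc9ccccc9)[C@H]2c1c(OCc9ccccc9)c(Br)c2c(c1OCc9ccccc9)[C@@H](c1c(OCc9ccccc9)cc(OCc9ccccc9)c3c1O[C@H](c8ccc(OCc9ccccc9)c(OCc9ccccc9)c8)[C@H](OCc9ccccc9)[C@H]3c1c(OCc9ccccc9)c(Br)c3c(c1OCc9ccccc9)C[C@H](OCc9ccccc9)[C@H](c8ccc(OCc9ccccc9)c(OCc9ccccc9)c8)O3)[C@H](OCc9ccccc9)[C@H](c8ccc(OCc9ccccc9)c(OCc9ccccc9)c8)O2 | intermediate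
25 | CNP0120618.2 | Oc1cc(O)c2c(c1)O[C@H](c1ccc(O)c(O)c1)[C@H](O)[C@H]2c1c(O)cc2c(c1O)[C@@H](c1c(O)cc(O)c3c1O[C@H](c1ccc(O)c(O)c1)[C@H](O)[C@H]3c1c(O)cc3c(c1O)C[C@H](O)[C@H](c1ccc(O)c(O)c1)O3)[C@H](O)[C@H](c1ccc(O)c(O)c1)O2 | target

Total step count: 14
Longest linear sequence: 10 steps (1, 2, 4, 5, 9, 10, 11, 12, 13, 14)

Steps most likely to fail

**Step 11 (key step).**
- What may go wrong: THF may compete with the C3 benzyloxy oxygen for magnesium and erode the facial selectivity. The substitution may also stall in the magnesium-rich medium.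
- The fallback sets C2 with hydride instead of the aryl nucleophile and runs the ring closure on its own.
- It sets out from 17. Addition of 19 without additive and aqueous quench should give the C2-epimeric carbinols F3.
- Dess–Martin oxidation should give the aryl ketone F4.
- LiBH(s-Bu)3 in THF at −78 °C is a non-chelating hydride that follows the polar Felkin–Anh model, and it should give the syn alcohol F5.
- KH and 18-crown-6 in THF then close O1–C8a, and the route is rejoined at 22.

**Step 9.**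
- What may go wrong: facial selectivity at the open C4 cation may be poor. The diol may also be lost through fragmentation or self-alkylation before the hindered C6 position reacts.
- The fallback replaces open-cation control by anchimeric assistance.
- It sets out from 11. Pivaloyl chloride and pyridine at 0 °C should acylate only the primary hydroxyl to give the primary pivalate F1.
- On ionisation with BF3·OEt2 the pivaloyl carbonyl oxygen should bridge C4 as a six-membered dioxanylium ion, with ring A and C3–OBn equatorial. Compound 15 should open it with inversion to give the adduct pivalate F2.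
- i-Bu2AlH in CH2Cl2 at −78 °C removes the ester, and the route is rejoined at 16.

**Step 12.**
- What may go wrong: hydride abstraction may compete at the diarylmethine of the upper unit or at C2, or the electron-rich upper ring A may be over-oxidised.
- The fallback installs the leaving group on the monomer and carries it as a thioether that only a thiophilic salt activates.
- It sets out from 15. DDQ and 2-ethoxyethanol should give the monomeric 4α-ether F6. 4-Methylbenzenethiol with BF3·OEt2 should exchange it for the 4α-thioether F7.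
- Friedel–Crafts alkylation with 11 under BF3·OEt2, which leaves the C–S bond alone, should give the thio adduct F8.
- Dess–Martin oxidation should give the thio aldehyde F9.
- The sequence of step 11 with 19 should give the 4α-thio dimer F10.
- AgBF4 in CH2Cl2/THF at 0 °C in the presence of excess 22 ionises the C–S bond, and the route is rejoined at 24.

Further compounds
F1 | step 9 | (2S,3S)-2-(benzyloxy)-3-[2,4-bis(benzyloxy)-6-fluorophenyl]-3-hydroxypropyl pivalate | c1ccccc1COc1cc(OCc2ccccc2)c([C@H](O)[C@H](COC(=O)C(C)(C)C)OCc2ccccc2)c(F)c1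
F2 | step 9 | pivalate ester of 16 | c9ccccc9COc1cc(OCc9ccccc9)c([C@@H]([C@H](COC(=O)C(C)(C)C)OCc9ccccc9)c2c(OCc9ccccc9)c(Br)c3c(c2OCc9ccccc9)C[C@H](OCc9ccccc9)[C@H](c8ccc(OCc9ccccc9)c(OCc9ccccc9)c8)O3)c(F)c1
F3 | step 11 | C2-epimeric carbinols from 17 and 19 (C2 undefined) | c9ccccc9COc1cc(OCc9ccccc9)c([C@@H]([C@H](C(O)c8ccc(OCc9ccccc9)c(OCc9ccccc9)c8)OCc9ccccc9)c2c(OCc9ccccc9)c(Br)c3c(c2OCc9ccccc9)C[C@H](OCc9ccccc9)[C@H](c8ccc(OCc9ccccc9)c(OCc9ccccc9)c8)O3)c(F)c1
F4 | step 11 | aryl ketone at C2 | c9ccccc9COc1cc(OCc9ccccc9)c([C@@H]([C@H](C(=O)c8ccc(OCc9ccccc9)c(OCc9ccccc9)c8)OCc9ccccc9)c2c(OCc9ccccc9)c(Br)c3c(c2OCc9ccccc9)C[C@H](OCc9ccccc9)[C@H](c8ccc(OCc9ccccc9)c(OCc9ccccc9)c8)O3)c(F)c1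
F5 | step 11 | (1R,2R,3S)-syn alcohol, the protonated form of 21 | c9ccccc9COc1cc(OCc9ccccc9)c([C@@H]([C@H]([C@H](O)c8ccc(OCc9ccccc9)c(OCc9ccccc9)c8)OCc9ccccc9)c2c(OCc9ccccc9)c(Br)c3c(c2OCc9ccccc9)C[C@H](OCc9ccccc9)[C@H](c8ccc(OCc9ccccc9)c(OCc9ccccc9)c8)O3)c(F)c1
F6 | step 12 | 8-bromo-4α-(2-ethoxyethoxy)-penta-O-benzyl-ent-epicatechin (3,4-trans) | c1ccccc1COc1cc(OCc2ccccc2)c2[C@@H](OCCOCC)[C@H](OCc3ccccc3)[C@H](c3ccc(OCc4ccccc4)c(OCc4ccccc4)c3)Oc2c1Br
F7 | step 12 | 8-bromo-4α-(4-methylphenylthio)-penta-O-benzyl-ent-epicatechin (3,4-trans) | c1ccccc1COc1cc(OCc2ccccc2)c2[C@@H](Sc3ccc(C)cc3)[C@H](OCc3ccccc3)[C@H](c3ccc(OCc4ccccc4)c(OCc4ccccc4)c3)Oc2c1Br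
F8 | step 12 | analogue of 16 with the 4α-(4-methylphenylthio) group on the flavan unit | c9ccccc9COc1cc(OCc9ccccc9)c([C@@H]([C@H](CO)OCc9ccccc9)c2c(OCc9ccccc9)c(Br)c3c(c2OCc9ccccc9)[C@@H](Sc7ccc(C)cc7)[C@H](OCc9ccccc9)[C@H](c8ccc(OCc9ccccc9)c(OCc9ccccc9)c8)O3)c(F)c1
F9 | step 12 | analogue of 17 with the 4α-(4-methylphenylthio) group on the flavan unit | c9ccccc9COc1cc(OCc9ccccc9)c([C@@H]([C@H](C=O)OCc9ccccc9)c2c(OCc9ccccc9)c(Br)c3c(c2OCc9ccccc9)[C@@H](Sc7ccc(C)cc7)[C@H](OCc9ccccc9)[C@H](c8ccc(OCc9ccccc9)c(OCc9ccccc9)c8)O3)c(F)c1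
F10 | step 12 | analogue of 22 with the 4α-(4-methylphenylthio) group on the lower unit | c9ccccc9COc1cc(OCc9ccccc9)c2c(c1)O[C@H](c8ccc(OCc9ccccc9)c(OCc9ccccc9)c8)[C@H](OCc9ccccc9)[C@H]2c1c(OCc9ccccc9)c(Br)c2c(c1OCc9ccccc9)[C@@H](Sc7ccc(C)cc7)[C@H](OCc9ccccc9)[C@H](c8ccc(OCc9ccccc9)c(OCc9ccccc9)c8)O2
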